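Single ring stands on average at 9.50% of the charge in Friday's run and at 17.0% in Thursday's, and my reckoning rests on that gap.

| flask | starting material | protic impurity | temperature | remark | time |
|---|---|---|---|---|---|
| Friday's | 0.80 M | 0.40 M | 71 °C | run made earlier |  |
| Thursday's | 0.80 M | 1.6 M | 96 °C | run made earlier |  |
| noon | 0.80 M | 0.800 M | 105 °C |  | 8.0 d |
| summer | 0.80 M | 0.800 M | 75 °C |  | 8.0 d |
| autumn | 0.80 M | 0.800 M | 90 °C |  | 8.0 d |
| dusk | 0.80 M | 0.800 M | 60 °C |  | 8.0 d |

| run | time / d | single ring / % | open dimer / % | open trimer / % |
|---|---|---|---|---|
| Friday's | 3.00 | 11 | 45 | 8 |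
| Friday's | 6.00 | 11 | 51 | 15 |
| Friday's | 10.0 | 7 | 50 | 16 |
| Friday's | 15.0 | 10 | 44 | 21 |
| Friday's | 25.0 | 10 | 40 | 21 |
| Friday's | 40.0 | 8 | 36 | 20 |
| Thursday's | 1.04 | 19 | 45 | 13 |
| Thursday's | 1.67 | 17 | 33 | 12 |
| Thursday's | 2.50 | 13 | 31 | 17 |
| Thursday's | 4.00 | 17 | 19 | 12 |
| Thursday's | 5.00 | 19 | 22 | 13 |
| Thursday's | 8.00 | 18 | 13 | 16 |
| Thursday's | 12.0 | 16 | 3 | 14 |

(standard deviation of a reading: 2 percentage points)

* the flask with the highest share of single ring in all that became single ring or open dimer or open trimer or ring dimer or isomer of the product ("all alike" if they lie within 1.5 percentage points) (noon / summer / autumn / dusk / all alike)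
* share of single ring in all that became single ring or open dimer or open trimer or ring dimer or isomer of the product, noon
* share of single ring in all that became single ring or open dimer or open trimer or ring dimer or isomer of the product, summer
* share of single ring in all that became single ring or open dimer or open trimer or ring dimer or isomer of the product, autumn
* share of single ring in all that became single ring or open dimer or open trimer or ring dimer or isomer of the product, dusk

- percentages count the starting material that a species holds: one open dimer or ring dimer counts as two
- percentages count the starting material that a species holds: one open trimer counts as three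

I first ask which settings must be known well. The reading time matters little once the plateau stands: in Thursday's run single ring goes from 19% to 16% while open dimer falls from 45% to 3%. Whether protic impurity matters is open: it moves from 0.40 M to 1.6 M together with the temperature, and the two runs cannot separate them. At one charge of 0.800 M, an impurity effect shifts the flasks together, whereas a temperature effect spreads them. I take temperature as the cause.

Between summer and autumn that gives 4.5 percentage points, the plateau rise: the points of single-ring plateau gained from one flask of this ladder to the next. My shares are then 19.7% for noon, 15.2% for autumn, 10.7% for summer and 6.20% for dusk, with noon highest. I trust dusk least: it lies outside both runs, and in Friday's run the three readings sum to 64.0% at 3.00 d but 77.0% at 6.00 d, which points to slow consumption in the cold.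

The forecast also names noon, with 19%, 11.5%, 15% and 8.5% for noon, summer, autumn and dusk, on the ground “I favour mainly temperature”. Its dusk stands above mine.

The simulation gives noon highest, with 21.3%, 11.7%, 16.4% and 11.6% for noon, summer, autumn and dusk.

    starting material → single ring (k = 8.10 × 10⁻⁶ s⁻¹, Ea = 109 kJ mol⁻¹)
    2 starting material → open dimer (k = 2.80 × 10⁻⁵ M⁻¹ s⁻¹, Ea = 95.0 kJ mol⁻¹)
    starting material + open dimer → open trimer (k = 9.60 × 10⁻⁶ M⁻¹ s⁻¹, Ea = 88.0 kJ mol⁻¹)
    open dimer → ring dimer (k = 1.10 × 10⁻⁶ s⁻¹, Ea = 121 kJ mol⁻¹)
    single ring ⇌ isomer of the product (K = 0.880, k = 3.10 × 10⁻⁵ s⁻¹, Ea = 117 kJ mol⁻¹, ΔH = −25.0 kJ mol⁻¹)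
    starting material + protic impurity → quenched substrate (k = 1.80 × 10⁻⁶ M⁻¹ s⁻¹, Ea = 98.0 kJ mol⁻¹)
    (constants at 90 °C)

In noon, half the turnover of two starting material to open dimer is done by 0.828 h, far sooner than the 8.0 d of the flask, whereas in dusk 28% of the starting material still stands at 8.00 d, with single ring at 8.04% of the charge and 11.6% of what reacted. From autumn to noon the share climbs 4.9 points against my plateau rise of 4.5 points. Scaled to a repeat of noon at 80 °C, the rise added to summer gives 13.2%, and that flask gives 13.2%.

Readings and results are simulated with made-up constants, and the scatter is random.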